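## The problem

Numbering used throughout: ring A holds C1 (CH carrying the side chain), C2 (acetonyl-bearing), C3 (methyl-bearing) and C4. C4a and C8a are the fusion atoms. Ring B holds C5 (CH2), C6 (CHMe), C7 (ketone) and C8 (CHMe). The side chain runs C1′ to C7′, and β is the face on which H-8a lies.

The target 33 is an octalin in which ring A is a 1,3-cyclohexadiene (C2=C3–C4=C4a) and ring B a 2,6-dimethylcyclohexanone, joined through C4a–C8a. Four stereocentres sit on the bicycle (C1, C8a, C8, C6), with all four hydrogens β, so the two methyl groups and the side chain are α. Two more sit on the trans epoxide (3′S,4′S), beyond a planar trisubstituted alkene. C8a can dictate C8 if both are made in one cycloaddition, and the shape of the bicycle can then set C6 and C1, but the epoxide is too remote for relay and needs reagent control.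

Because C1 is tied back to C4 through ring A, it must be equatorial on ring B. In a chair this forces both α-methyl groups axial, so the C6/C8 configuration cannot be trusted to equilibration in the final skeleton. It has to be set in another ring system and the C7 ketone unveiled last, without base.

Other fragile elements are the acetonyl group (a β,γ-unsaturated ketone with a doubly activated CH2), the doubly allylic H-1, and the vinyl epoxide conjugated to an acrylic acid, which is sensitive to acid and to zerovalent palladium.

The feature that opens the structure is that the six carbons of ring A form a 2,3-disubstituted 1,4-benzoquinone pattern with oxygen at C1 and C4. Ring B is then the [4+2] adduct of the unsubstituted C4a=C8a bond with a C5–C8 diene carrying oxygen at C7 and methyl groups at C6 and C8.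

## Retrosynthesis

**End game (33 ⇐ 32 ⇐ 31 ⇐ 30).** No skeletal bond is cut. Both ketones are traced back to secondary carbinols and the acid to a methyl ester. The order matters: the ester is saponified while no ketone is present, and one neutral Dess–Martin oxidation then creates the C7 ketone and the acetonyl ketone together, so C6, C8 and the β,γ-enone never meet base. Precursor 30 carries the two carbinols as silyl ethers.

**Acrylate and epoxide (30 ⇐ 28 ⇐ 27).** The C5′=C6′ bond is cut by a Wittig transform and the two epoxide C–O bonds are cut to the (E,E)-dienol 27. A hydroxyl-directed titanium tartrate epoxidation is preferred to any substrate-controlled oxidation because the ring stereocentres are too far away. The allylic alcohol also makes the reaction site-selective for C3′=C4′ among five alkenes. The forward reaction must tolerate a vinyl epoxide product.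

**Dienol chain (27 ⇐ 26 ⇐ 25 ⇐ 24).** The C3′=C4′ and C1′=C2′ bonds are cut by two stabilised-ylide olefinations, back to the C1 aldehyde 24. Joining a preformed epoxide-bearing chain at C1′=C2′ would need a carbanion next to an epoxide, which would eliminate, so the chain is grown linearly. The forward steps must be (E)-selective and must not enolise 24.

**C1–C1′ bond (24 ⇐ 23 ⇐ 21 ⇐ 20).** The formyl carbon is cut from C1, leaving dienone 20. Methylenation followed by hydroboration is chosen over a basic methoxymethylene olefination because enolisation of 20 toward C8a would be thermodynamically downhill. It is chosen over vinyl-metal addition and deoxygenation because a bis-allylic cation offers no control. The borane must add to the β face of the exocyclic alkene, which sets H-1 cis to H-8a.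

**Ring-A diene (20 ⇐ 19 ⇐ 18 ⇐ 16).** The C4–H bond is replaced by C4–O: the diene is traced to the enol triflate 18 of the C4 enone 16, and the C1 ketone to its dimethyl ketal. Dehydration of a C4 allylic alcohol could lose any of four protons, whereas kinetic enolisation toward C4a followed by palladium-catalysed reduction fixes the C4=C4a bond by construction.

**Ring-B oxygen (16 ⇐ 15 ⇐ 14 ⇐ 13).** The C7 silyl ether is traced to the C7 ketone 14 and this to the enol silyl ether 13. C6 is set by protonation while the bicycle is still cis-fused, where C1 can be axial on ring B and both methyl groups equatorial. C7 is then locked as a carbinol until the last step.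

**Cycloaddition (13 ⇐ 10 + 12).** The C8–C8a and C4a–C5 bonds are cut, opening ring B. The precursors are a flat quinone monoketal 10 and a five-carbon diene 12, and one catalytic step creates C4a, C8a and C8. The forward reaction needs site, regio-, endo and enantioselectivity at once.

**Monoketal (10 ⇐ 9 ⇐ 8).** The ketal is traced to a para-methoxyphenol. Oxidative dearomatisation places the ketone at the phenol carbon (C4) and the ketal at the methoxy carbon (C1). Partial hydrolysis of a bis-ketal would not be selective here, because both flanking positions carry alkyl groups.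

**Arene and diene (8 ⇐ 7 ⇐ 4 + 5; 4 ⇐ 2 ⇐ 1; 12 ⇐ 11).** The aryl–CH2 bond is cut to aryllithium 6 and (S)-propylene oxide 5, and the aryl–CH3 bond to a directed metalation of 2. Electrophilic bromination of a hydroquinone ether that already carries the methyl group would put the halogen para to it. The catalogue phenol 1 has the bromine in the right place, and the methyl group enters between bromine and the acetal oxygen. Diene 12 comes from enone 11 by soft enolisation.

## Roads not taken

**Alternative 1:** The cut is C1–C2, C3–C4 and C4a–C8a at once. In the forward step [Rh(cod)2]BF4 with BINAP would join two alkynes and a (Z)-alkene of one ester-tethered chain to give the tricyclic dienyl δ-lactone A1.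
- Merits: three C–C bonds and both carbocycles in one step; the ring-A diene arrives in place with no elimination; syn addition to the (Z)-alkene gives H-1 and H-8a cis; the lactone carbons become C1′ and the acetonyl chain.
- Weak points: the acyclic chain must already hold the C6–C8 stereotriad, which is a separate polypropionate synthesis. The ester tether prefers the conformation that keeps the reacting ends apart, both tethers close six-membered rings, and the face of the alkene relative to C8 depends on a ligand–substrate match.
- Comparison: A1 is better than the chosen plan for the diene and for C1, which there cost six steps. The chosen plan sets against this a one-step catalytic entry to all ring stereocentres from two simple partners.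

**Alternative 2:** The cut is C4a–C5, with a C3–C7 bond formed in the retro direction. In the forward step KH and 18-crown-6 would trigger an anionic oxy-Cope shift of an isopropenyl carbinol on a bicyclo[2.2.2]octene to give the cis-fused octalone A2.
- Merits: the [3,3] shift is stereospecific, and ring B arrives with C7 already a ketone and both methyl groups in place. In this respect it is better than the chosen plan, which reduces and reoxidises C7.
- Weak points: ring A of A2 is in the wrong state. C2 is a ketal without its carbon substituent, the alkene is C3=C4, and C4a is saturated, so the acetonyl group and the diene both remain to be built. The absolute configuration would need an asymmetric dearomatisation or a resolution.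
- Comparison: the chosen adduct 13 maps every ring-A carbon with its final substituent and gets its absolute configuration from a catalyst.

**Alternative 3:** The cut is C4a–C8a. In the forward step SmI2 (divalent samarium) would reduce a C4a ketone in a ten-membered ring to a ketyl that adds across the ring to a (Z)-enone, giving the C4a-hydroxy decalone A3.
- Merits: the side chain is in place before the bicycle forms, which is more convergent than the linear growth from C1 in the chosen plan, and the C4a oxygen is a handle for the C4=C4a alkene.
- Weak points: a ten-membered dienedione with defined alkene geometry and three stereocentres is a major task. C8a and C8 would be set by the conformation of a medium ring and by protonation of a samarium enolate. Dehydration of the tertiary carbinol can go toward C4, C5 or C8a.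
- Comparison: the chosen plan gives up some convergence but fixes every ring centre through a compact, well-understood transition state or a predictable facial bias.

Key step: step 8

Remark: C7 is drawn as the axial α-carbinol expected from equatorial hydride delivery; either epimer would serve, because C7 is returned to a ketone in the last step.

## Route

Step 1
Reactants: 1 3-bromo-4-methoxyphenol
Product: 2 2-bromo-1-methoxy-4-(methoxymethoxy)benzene
Conditions: MOMCl, i-Pr2NEt, CH2Cl2, 0 °C to rt
Reagents that add atoms: chloromethyl methyl ether, COCCl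
Why: O-Alkylation of the phenol (Williamson type); the methoxymethyl ether survives both organolithium steps and acts as a second ortho-director in step 2.

Step 2
Reactants: 2 2-bromo-1-methoxy-4-(methoxymethoxy)benzene
Product: 4 2-bromo-1-methoxy-4-(methoxymethoxy)-3-methylbenzene, via lithiated arene 3 (not isolated)
Conditions: LiN(i-Pr)2, THF, −78 °C; then MeI, −78 °C
Reagents that add atoms: iodomethane, CI
Why: Directed ortho-metalation: the C–H between bromine and the acetal oxygen is the most acidic ring position, and the 2-bromoaryllithium is methylated below the temperature at which it would lose LiBr to an aryne.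

Step 3
Reactants: 4 2-bromo-1-methoxy-4-(methoxymethoxy)-3-methylbenzene; 5 (S)-propylene oxide
Product: 7 (2S)-1-[6-methoxy-3-(methoxymethoxy)-2-methylphenyl]propan-2-ol, via aryllithium 6 (not isolated)
Conditions: n-BuLi, THF, −78 °C; then 5, BF3·OEt2, −78 °C
Reagents that add atoms: none
Why: Bromine–lithium exchange, then BF3-assisted epoxide opening at the unsubstituted carbon; the stereocentre of 5 is not touched, so the carbinol stays (S).

Step 4
Reactants: 7 (2S)-1-[6-methoxy-3-(methoxymethoxy)-2-methylphenyl]propan-2-ol
Product: 8 3-[(2S)-2-hydroxypropyl]-4-methoxy-2-methylphenol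
Conditions: HCl (cat.), MeOH, 45 °C
Reagents that add atoms: none
Why: Acid-catalysed acetal exchange removes the aryl methoxymethyl group as dimethoxymethane; the aryl methyl ether and the secondary alcohol are inert.

Step 5
Reactants: 8 3-[(2S)-2-hydroxypropyl]-4-methoxy-2-methylphenol
Product: 9 3-[(2S)-2-hydroxypropyl]-4,4-dimethoxy-2-methylcyclohexa-2,5-dien-1-one
Conditions: PhI(OAc)2, MeOH, 0 °C
Reagents that add atoms: methanol, CO
Why: Hypervalent-iodine oxidative dearomatisation of a para-methoxyphenol: the phenol carbon becomes the ketone and methanol adds at the methoxy-bearing carbon, so the positions of ketone (C4) and ketal (C1) are fixed by the substrate.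

Step 6
Reactants: 9 3-[(2S)-2-hydroxypropyl]-4,4-dimethoxy-2-methylcyclohexa-2,5-dien-1-one
Product: 10 3-[(2S)-2-(tert-butyldimethylsilyloxy)propyl]-4,4-dimethoxy-2-methylcyclohexa-2,5-dien-1-one
Conditions: TBSCl, imidazole, DMF, rt
Reagents that add atoms: tert-butyldimethylsilyl chloride, CC(C)(C)[Si](C)(C)Cl
Why: Standard silylation of a secondary alcohol under non-acidic conditions that leave the dienone ketal intact; the hydroxyl has to be capped before it meets the cationic boron catalyst.

Step 7
Reactants: 11 2-methylpent-1-en-3-one
Product: 12 (Z)-2-methyl-3-(triisopropylsilyloxy)penta-1,3-diene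
Conditions: i-Pr3SiOTf, Et3N, Et2O, 0 °C
Reagents that add atoms: triisopropylsilyl triflate, CC(C)[Si](OS(=O)(=O)C(F)(F)F)(C(C)C)C(C)C
Why: Soft enolisation of an ethyl ketone with a silyl triflate and a tertiary amine gives the (Z)-enol silyl ether, which places the terminal methyl group outside the s-cis diene; the bulky silyl group is chosen for step 8.

Step 8
Reactants: 10 silylated quinone monoketal; 12 (Z)-silyloxy diene
Product: 13 cis-fused enol silyl ether adduct (H-4a and H-8a β; 8α-methyl)
Conditions: (R)-B-o-tolyl oxazaborolidine [from (R)-diphenylprolinol and (o-TolBO)3] (20 mol%), HNTf2 (18 mol%), CH2Cl2, −78 to −40 °C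
Reagents that add atoms: none
Why: The protonated oxazaborolidine binds the only carbonyl of 10 (C4) through the lone pair syn to C4a–H, lowering the LUMO of the C4a=C8a bond, and the diene adds in a concerted, asynchronous [4π+2π] process in which C8–C8a bond formation leads. The closest known reaction type is the oxazaborolidinium-catalysed enantioselective Diels–Alder reaction of quinones and quinone monoketals with 2-silyloxy dienes. Ring B is closed by intermolecular cycloaddition, that is by two σ-bonds (C8–C8a and C4a–C5) formed suprafacially on both partners, not by cyclisation of a chain. C4a and C8a arise cis because the dienophile is a cis-alkene, and their absolute sense is set by the catalyst: in the accepted binding model the aryl group on the carbinol carbon of the (R)-catalyst covers one face, so the diene should add to the face from which the sequence C4, C4a, C8a, C1 runs anticlockwise. C8 is set by the endo transition state together with the (Z)-enol ether geometry, which places the outside methyl group cis to C1 and trans to H-8a. Site selectivity is needed and comes from substitution, since C2=C3 is tetrasubstituted and its α-carbon has no hydrogen for the catalyst to engage. Regioselectivity is needed and comes from the silyloxy group, the strongest donor of the diene, which makes C8 the nucleophilic terminus that bonds to the β-carbon C8a. The triisopropylsilyl group slows silyl transfer to triflimide, which would otherwise start an achiral background reaction.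

Step 9
Reactants: 13 cis-fused enol silyl ether adduct
Product: 14 cis-fused 4,7-diketone (6α,8α-dimethyl)
Conditions: Bu4NF, AcOH, THF, −20 to 0 °C
Reagents that add atoms: none
Why: Fluoride cleaves the enol silyl ether far faster than the secondary alkyl silyl ether, and the buffered enol(ate) is protonated at C6 axially from the convex β face, which gives the equatorial 6α-methyl group; this is also the more stable epimer of the cis-fused chair in which C1 is axial on ring B. The acetic acid buffer avoids epimerisation at C4a and C8.

Step 10
Reactants: 14 cis-fused 4,7-diketone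
Product: 15 7α-hydroxy enone
Conditions: NaBH4, MeOH/CH2Cl2, −40 °C
Reagents that add atoms: none
Why: Chemoselective borohydride reduction: the saturated C7 ketone is more electrophilic than the tetrasubstituted C4 enone. Hydride should enter equatorially from the β side because the axial path is blocked by the axial C8a–C1 bond.

Step 11
Reactants: 15 7α-hydroxy enone
Product: 16 7α-triethylsilyloxy enone
Conditions: Et3SiOTf, 2,6-lutidine, CH2Cl2, −78 to 0 °C
Reagents that add atoms: triethylsilyl triflate, CC[Si](CC)(CC)OS(=O)(=O)C(F)(F)F
Why: Silyl triflate silylation of a hindered secondary alcohol; the triethylsilyl ether is robust enough for the sequence yet is removed easily by fluoride from this crowded position at the end.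

Step 12
Reactants: 16 7α-triethylsilyloxy enone
Product: 18 C4 dienyl triflate (C2=C3 and C4=C4a), via potassium dienolate 17 (not isolated)
Conditions: KN(SiMe3)2, THF, −78 °C; then N-(5-chloropyridin-2-yl)bis(trifluoromethanesulfonyl)imide, −78 to −20 °C
Reagents that add atoms: N-(5-chloropyridin-2-yl)bis(trifluoromethanesulfonyl)imide, FC(F)(F)S(=O)(=O)N(c1ccc(Cl)cn1)S(=O)(=O)C(F)(F)F
Why: Kinetic α′-deprotonation of the enone at C4a (C4 is the only enolisable carbonyl left) gives the cross-conjugated dienolate, which is O-sulfonylated; this fixes the C4=C4a bond regiospecifically.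

Step 13
Reactants: 18 C4 dienyl triflate
Product: 20 C1 dienone (C1=O conjugated with C2=C3–C4=C4a), via dienyl dimethyl ketal 19 (not isolated)
Conditions: Pd(OAc)2 (5 mol%), PPh3, Et3N, HCO2H, DMF, 60 °C; then PPTS, acetone/H2O, 0 °C
Reagents that add atoms: water, O
Why: Palladium-catalysed formate reduction of an enol triflate (oxidative addition, formate exchange, loss of CO2, C–H reductive elimination) replaces OTf by H without moving either double bond. The doubly allylic ketal then ionises readily and is hydrolysed by very mild acid, which spares both silyl ethers.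

Step 14
Reactants: 20 C1 dienone
Product: 21 1-methylidene triene
Conditions: Cp2TiMe2, toluene, 70 °C, dark
Reagents that add atoms: dimethyltitanocene, C[Ti+2]C.c1cc[cH-]c1.c1cc[cH-]c1
Why: Petasis methylenation: the titanium methylidene is non-basic, so the hindered dienone is methylenated without enolisation toward C8a.

Step 15
Reactants: 21 1-methylidene triene
Product: 23 1α-hydroxymethyl diene (H-1 β), via alkylborane 22 (not isolated)
Conditions: 9-BBN, THF, 0 °C to rt; then NaOH, H2O2, 0 °C
Reagents that add atoms: 9-borabicyclo[3.3.1]nonane, B1C2CCCC1CCC2; hydrogen peroxide, OO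
Why: Anti-Markovnikov hydroboration–oxidation; the bulky borane reacts only with the 1,1-disubstituted exocyclic alkene. It adds syn from the β face, the face of H-8a and away from C8 and ring B, so H-1 is delivered cis to H-8a and the CH2OH group ends up α and pseudoaxial.

Step 16
Reactants: 23 1α-hydroxymethyl diene
Product: 24 1α-formyl diene
Conditions: Dess–Martin periodinane, NaHCO3, CH2Cl2, 0 °C
Reagents that add atoms: none
Why: Dess–Martin oxidation under buffered, near-neutral conditions should give the β,γ-unsaturated aldehyde without epimerisation at C1 or migration of the diene; it is used at once.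

Step 17
Reactants: 24 1α-formyl diene
Product: 25 (E)-enal (C1′=C2′ installed; C3′ aldehyde)
Conditions: Ph3P=C(Me)CHO, toluene, 90 °C
Reagents that add atoms: 2-(triphenylphosphoranylidene)propanal, CC(C=O)=P(c1ccccc1)(c1ccccc1)c1ccccc1
Why: Wittig olefination with a formyl-stabilised ylide is (E)-selective, and the ylide is too weak a base to enolise the aldehyde to a significant extent.

Step 18
Reactants: 25 (E)-enal
Product: 26 ethyl (E,E)-dienoate
Conditions: Ph3P=C(Me)CO2Et, toluene, 80 °C
Reagents that add atoms: ethyl 2-(triphenylphosphoranylidene)propanoate, CCOC(=O)C(C)=P(c1ccccc1)(c1ccccc1)c1ccccc1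
Why: Second stabilised Wittig olefination; the ester-stabilised ylide gives the (E)-trisubstituted C3′=C4′ alkene.

Step 19
Reactants: 26 ethyl (E,E)-dienoate
Product: 27 (E,E)-dienol
Conditions: i-Bu2AlH, CH2Cl2, −78 °C
Reagents that add atoms: none
Why: 1,2-Reduction of the conjugated ester to the allylic alcohol; the silyl ethers and the ring diene are inert to the aluminium hydride.

Step 20
Reactants: 27 (E,E)-dienol
Product: 28 (3′S,4′S)-epoxy alcohol
Conditions: Ti(Oi-Pr)4 (10 mol%), L-(+)-diethyl tartrate (12 mol%), t-BuOOH, 4 Å molecular sieves, CH2Cl2, −20 °C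
Reagents that add atoms: tert-butyl hydroperoxide, CC(C)(C)OO
Why: Sharpless asymmetric epoxidation: only the alkene of the allylic alcohol is oxidised. With L-(+)-tartrate an (E)-2-methyl allylic alcohol gives the (2S,3S)-epoxy alcohol, which is (3′S,4′S) in the target, and the ring stereocentres are too remote to interfere.

Step 21
Reactants: 28 (3′S,4′S)-epoxy alcohol
Product: 30 methyl (E)-enoate (bis-silyl ether), via epoxy aldehyde 29 (not isolated)
Conditions: Dess–Martin periodinane, NaHCO3, CH2Cl2, 0 °C; then Ph3P=CHCO2Me, rt
Reagents that add atoms: methyl (triphenylphosphoranylidene)acetate, COC(=O)C=P(c1ccccc1)(c1ccccc1)c1ccccc1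
Why: Dess–Martin oxidation followed by Wittig olefination of the crude epoxy aldehyde; C4′ is quaternary, so the aldehyde can neither epimerise nor eliminate, and the stabilised ylide gives the (E)-acrylate.

Step 22
Reactants: 30 methyl (E)-enoate (bis-silyl ether)
Product: 31 dihydroxy methyl ester
Conditions: Bu4NF, THF, 0 °C to rt
Reagents that add atoms: none
Why: Fluoride cleaves both silyl ethers; no ketone is present yet, so the basic fluoride meets no epimerisable centre.

Step 23
Reactants: 31 dihydroxy methyl ester
Product: 32 dihydroxy acid
Conditions: LiOH, THF/MeOH/H2O, 0 °C to rt; then 0.5 M HCl to pH 4, 0 °C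
Reagents that add atoms: lithium hydroxide, [Li+].[OH-]
Why: Saponification is run while C7 and the side-chain carbon are still carbinols. C4′ carries no hydrogen, so the γ,δ-epoxy enoate has no base-induced elimination path.

Step 24
Reactants: 32 dihydroxy acid
Product: 33 target CNP0214881.1
Conditions: Dess–Martin periodinane, NaHCO3, CH2Cl2, 0 °C to rt
Reagents that add atoms: none
Why: Double Dess–Martin oxidation of the two secondary carbinols under near-neutral conditions; C6 and C8 become α to a ketone only in this non-epimerising last step, and the acetonyl ketone forms without conjugation.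

## Compound list

1 | 3-bromo-4-methoxyphenol | COc1ccc(O)cc1Br | starting material
2 | 2-bromo-1-methoxy-4-(methoxymethoxy)benzene | COCOc1ccc(OC)c(Br)c1 | intermediate
3 | [2-bromo-3-methoxy-6-(methoxymethoxy)phenyl]lithium | COCOc1ccc(OC)c(Br)c1[Li] | intermediate
4 | 2-bromo-1-methoxy-4-(methoxymethoxy)-3-methylbenzene | COCOc1ccc(OC)c(Br)c1C | intermediate
5 | (S)-propylene oxide, (2S)-2-methyloxirane | C[C@H]1CO1 | starting material
6 | [6-methoxy-3-(methoxymethoxy)-2-methylphenyl]lithium | COCOc1ccc(OC)c([Li])c1C | intermediate
7 | (2S)-1-[6-methoxy-3-(methoxymethoxy)-2-methylphenyl]propan-2-ol | COCOc1ccc(OC)c(C[C@H](C)O)c1C | intermediate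
8 | 3-[(2S)-2-hydroxypropyl]-4-methoxy-2-methylphenol | COc1ccc(O)c(C)c1C[C@H](C)O | intermediate
9 | 3-[(2S)-2-hydroxypropyl]-4,4-dimethoxy-2-methylcyclohexa-2,5-dien-1-one | C[C@H](O)CC1=C(C)C(=O)C=CC1(OC)OC | intermediate
10 | 3-[(2S)-2-(tert-butyldimethylsilyloxy)propyl]-4,4-dimethoxy-2-methylcyclohexa-2,5-dien-1-one (C1 ketal, C4 ketone) | C[C@H](O[Si](C)(C)C(C)(C)C)CC1=C(C)C(=O)C=CC1(OC)OC | intermediate
11 | 2-methylpent-1-en-3-one | CCC(=O)C(C)=C | starting material
12 | (Z)-2-methyl-3-(triisopropylsilyloxy)penta-1,3-diene | C=C(C)/C(O[Si](C(C)C)(C(C)C)C(C)C)=C/C | intermediate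
13 | cis-fused adduct: C1 dimethyl ketal, C2 (2S)-2-TBSO-propyl, C3 methyl, C4 ketone, C6=C7 triisopropylsilyl enol ether, 8α-methyl, H-4a and H-8a β | C[C@H](O[Si](C)(C)C(C)(C)C)CC1=C(C)C(=O)[C@@H]2CC(C)=C(O[Si](C(C)C)(C(C)C)C(C)C)[C@H](C)[C@@H]2C1(OC)OC | intermediate
14 | cis-fused 4,7-diketone: as 13 with C7 ketone, 6α- and 8α-methyl | C[C@H](O[Si](C)(C)C(C)(C)C)CC1=C(C)C(=O)[C@@H]2C[C@H](C)C(=O)[C@H](C)[C@@H]2C1(OC)OC | intermediate
15 | 7α-hydroxy enone: as 14 with C7 carbinol (OH α, H-7 β) | C[C@H](O[Si](C)(C)C(C)(C)C)CC1=C(C)C(=O)[C@@H]2C[C@H](C)[C@H](O)[C@H](C)[C@@H]2C1(OC)OC | intermediate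
16 | 7α-triethylsilyl ether of 15 | C[C@H](O[Si](C)(C)C(C)(C)C)CC1=C(C)C(=O)[C@@H]2C[C@H](C)[C@H](O[Si](CC)(CC)CC)[C@H](C)[C@@H]2C1(OC)OC | intermediate
17 | potassium C4-O dienolate of 16 (C4=C4a, C2=C3) | C[C@H](O[Si](C)(C)C(C)(C)C)CC1=C(C)C([O-])=C2C[C@H](C)[C@H](O[Si](CC)(CC)CC)[C@H](C)[C@@H]2C1(OC)OC.[K+] | intermediate
18 | C4 dienyl triflate: C4 OTf, C4=C4a and C2=C3, C1 dimethyl ketal, H-8a β | C[C@H](O[Si](C)(C)C(C)(C)C)CC1=C(C)C(OS(=O)(=O)C(F)(F)F)=C2C[C@H](C)[C@H](O[Si](CC)(CC)CC)[C@H](C)[C@@H]2C1(OC)OC | intermediate
19 | dienyl dimethyl ketal: 18 with H at C4 | C[C@H](O[Si](C)(C)C(C)(C)C)CC1=C(C)C=C2C[C@H](C)[C@H](O[Si](CC)(CC)CC)[C@H](C)[C@@H]2C1(OC)OC | intermediate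
20 | C1 dienone: C1 ketone conjugated with C2=C3–C4=C4a, 6α,8α-dimethyl, 7α-OTES, H-8a β | C[C@H](O[Si](C)(C)C(C)(C)C)CC1=C(C)C=C2C[C@H](C)[C@H](O[Si](CC)(CC)CC)[C@H](C)[C@@H]2C1=O | intermediate
21 | 1-methylidene triene derived from 20 | C[C@H](O[Si](C)(C)C(C)(C)C)CC1=C(C)C=C2C[C@H](C)[C@H](O[Si](CC)(CC)CC)[C@H](C)[C@@H]2C1=C | intermediate
22 | B-alkyl-9-borabicyclo[3.3.1]nonane: C1 carries β-H and α-CH2–B | C[C@H](O[Si](C)(C)C(C)(C)C)CC1=C(C)C=C2C[C@H](C)[C@H](O[Si](CC)(CC)CC)[C@H](C)[C@@H]2[C@@H]1CB3C4CCCC3CCC4 | intermediate
23 | 1α-hydroxymethyl diene (H-1 β, cis to H-8a) | C[C@H](O[Si](C)(C)C(C)(C)C)CC1=C(C)C=C2C[C@H](C)[C@H](O[Si](CC)(CC)CC)[C@H](C)[C@@H]2[C@@H]1CO | intermediate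
24 | 1α-formyl diene | C[C@H](O[Si](C)(C)C(C)(C)C)CC1=C(C)C=C2C[C@H](C)[C@H](O[Si](CC)(CC)CC)[C@H](C)[C@@H]2[C@@H]1C=O | intermediate
25 | (E)-enal: C1–CH=C(Me)–CHO | C[C@H](O[Si](C)(C)C(C)(C)C)CC1=C(C)C=C2C[C@H](C)[C@H](O[Si](CC)(CC)CC)[C@H](C)[C@@H]2[C@@H]1/C=C(\C)C=O | intermediate
26 | ethyl (2E,4E)-2,4-dimethylpenta-2,4-dienoate attached at C1 | C[C@H](O[Si](C)(C)C(C)(C)C)CC1=C(C)C=C2C[C@H](C)[C@H](O[Si](CC)(CC)CC)[C@H](C)[C@@H]2[C@@H]1/C=C(\C)/C=C(\C)C(=O)OCC | intermediate
27 | (E,E)-dienol (C5′ alcohol) | C[C@H](O[Si](C)(C)C(C)(C)C)CC1=C(C)C=C2C[C@H](C)[C@H](O[Si](CC)(CC)CC)[C@H](C)[C@@H]2[C@@H]1/C=C(\C)/C=C(\C)CO | intermediate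
28 | (3′S,4′S)-epoxy alcohol | C[C@H](O[Si](C)(C)C(C)(C)C)CC1=C(C)C=C2C[C@H](C)[C@H](O[Si](CC)(CC)CC)[C@H](C)[C@@H]2[C@@H]1/C=C(\C)[C@@H]1O[C@@]1(C)CO | intermediate
29 | (3′S,4′R)-epoxy aldehyde | C[C@H](O[Si](C)(C)C(C)(C)C)CC1=C(C)C=C2C[C@H](C)[C@H](O[Si](CC)(CC)CC)[C@H](C)[C@@H]2[C@@H]1/C=C(\C)[C@@H]1O[C@@]1(C)C=O | intermediate
30 | methyl (E)-enoate with 7α-OTES and side-chain OTBS | C[C@H](O[Si](C)(C)C(C)(C)C)CC1=C(C)C=C2C[C@H](C)[C@H](O[Si](CC)(CC)CC)[C@H](C)[C@@H]2[C@@H]1/C=C(\C)[C@@H]1O[C@@]1(C)/C=C/C(=O)OC | intermediate
31 | dihydroxy methyl ester (7α-OH, (2S)-2-hydroxypropyl at C2) | C[C@H](O)CC1=C(C)C=C2C[C@H](C)[C@H](O)[C@H](C)[C@@H]2[C@@H]1/C=C(\C)[C@@H]1O[C@@]1(C)/C=C/C(=O)OC | intermediate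
32 | dihydroxy acid | C[C@H](O)CC1=C(C)C=C2C[C@H](C)[C@H](O)[C@H](C)[C@@H]2[C@@H]1/C=C(\C)[C@@H]1O[C@@]1(C)/C=C/C(=O)O | intermediate
33 | CNP0214881.1 | CC(=O)CC1=C(C)C=C2C[C@H](C)C(=O)[C@H](C)[C@@H]2[C@@H]1/C=C(\C)[C@@H]1O[C@@]1(C)/C=C/C(=O)O | target

## Step count and least certain steps

Total: 24 steps. Longest linear sequence: 23 steps (steps 1–6 and 8–24, from 1 to 33); diene 12 is made in one step on a side branch.

**Step 8 (key step).** The most likely failure is erosion of enantioselectivity, either through an achiral background cycloaddition started by silyl transfer to triflimide or through a second binding mode of the ketal-bearing dienone. Loss of regiocontrol, if the two methyl groups of the diene outweigh the silyloxy group, is the second concern. The sense of induction is assigned from the binding model, and the antipodal aminoalcohol is equally available.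

Fallback: 10 and 12 are combined without catalyst in toluene at 80–100 °C. This should give 13 together with the ring-antipodal diastereomeric adduct F1. Both carry the same (S)-silyloxypropyl group, so they are diastereomers and are separated by preparative chromatography, with the side-chain stereocentre serving as an internal resolving handle. The route is rejoined at 13.

**Step 10.** The likely failure is competing 1,2-reduction of the C4 enone, because both carbonyls are hindered.

Fallback: from 14, both carbonyls are reduced with NaBH4/CeCl3·7H2O to the diol F2. MnO2 in CH2Cl2 then reoxidises only the allylic C4 carbinol, returning to 15.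

**Step 12.** The likely failure is competing γ-deprotonation at the side-chain methylene on C2, or slow removal of the hindered ring-fusion hydrogen, leading to an isomeric dienyl triflate.

Fallback: from 16, condensation with 2,4,6-triisopropylbenzenesulfonyl hydrazide gives the trisylhydrazone F3. Excess n-BuLi in THF/TMEDA (−78 to 0 °C, Shapiro reaction) removes H-4a and expels sulfinate and nitrogen, and the C4 vinyllithium is protonated on work-up to give 19. This is hydrolysed as in step 13, rejoining the route at 20.

**Step 15.** The likely failure is insufficient facial selectivity of hydroboration, or competing attack of the borane on the ring diene.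

Fallback: from 20, olefination with Ph3P=CHOMe (from the phosphonium chloride and KN(SiMe3)2, low temperature) gives the methyl enol ether F4. Mild acid hydrolysis then allows the aldehyde to equilibrate at C1, where the α, pseudoaxial formyl group is expected to be the stable epimer because it avoids strain with the C2 substituent. The route is rejoined at 24.

**Step 17.** The likely failure is thermal enolisation of the β,γ-unsaturated aldehyde (epimerisation at C1 or migration of the diene into conjugation) before the sluggish formyl ylide reacts.

Fallback: from 24, the more reactive Ph3P=C(Me)CO2Et is used at room temperature to give the enoate F5. Reduction with i-Bu2AlH gives the allylic alcohol F6, and MnO2 oxidation returns to 25. This is a change of route by way of the ester oxidation level, at a cost of two steps.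

## Further compounds

F1 | step 8 | ring-antipodal diastereomer of 13 (H-4a and H-8a α, 8β-methyl, same (S)-side chain) | C[C@H](O[Si](C)(C)C(C)(C)C)CC1=C(C)C(=O)[C@H]2CC(C)=C(O[Si](C(C)C)(C(C)C)C(C)C)[C@@H](C)[C@H]2C1(OC)OC
F2 | step 10 | 4,7-diol from exhaustive reduction of 14 (C4 carbinol drawn as the α-epimer; either epimer is oxidised alike) | C[C@H](O[Si](C)(C)C(C)(C)C)CC1=C(C)[C@H](O)[C@@H]2C[C@H](C)[C@H](O)[C@H](C)[C@@H]2C1(OC)OC
F3 | step 12 | C4 2,4,6-triisopropylbenzenesulfonylhydrazone of 16 | C[C@H](O[Si](C)(C)C(C)(C)C)CC1=C(C)C(=NNS(=O)(=O)c3c(C(C)C)cc(C(C)C)cc3C(C)C)[C@@H]2C[C@H](C)[C@H](O[Si](CC)(CC)CC)[C@H](C)[C@@H]2C1(OC)OC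
F4 | step 15 | C1 methoxymethylidene enol ether of 20 (E/Z mixture) | C[C@H](O[Si](C)(C)C(C)(C)C)CC1=C(C)C=C2C[C@H](C)[C@H](O[Si](CC)(CC)CC)[C@H](C)[C@@H]2C1=COC
F5 | step 17 | ethyl (E)-2-methylpropenoate attached at C1 | C[C@H](O[Si](C)(C)C(C)(C)C)CC1=C(C)C=C2C[C@H](C)[C@H](O[Si](CC)(CC)CC)[C@H](C)[C@@H]2[C@@H]1/C=C(\C)C(=O)OCC
F6 | step 17 | (E)-allylic alcohol C1–CH=C(Me)–CH2OH | C[C@H](O[Si](C)(C)C(C)(C)C)CC1=C(C)C=C2C[C@H](C)[C@H](O[Si](CC)(CC)CC)[C@H](C)[C@@H]2[C@@H]1/C=C(\C)CO
A1 | alternative 1 | tricyclic dienyl δ-lactone | O=C1CC2=C(C)C=C3C[C@H](C)[C@@H](O[Si](C)(C)C(C)(C)C)[C@H](C)[C@@H]3[C@@H]2CO1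
A2 | alternative 2 | cis-fused octalone with C3=C4 alkene and C2 dioxolane | CC1=C[C@@H]2C[C@H](C)C(=O)[C@H](C)[C@@H]2[C@H](CO[Si](C)(C)C(C)(C)C)C13OCCO3
A3 | alternative 3 | cis-fused C4a-hydroxy decal-7-one | C[C@H](O[Si](C)(C)C(C)(C)C)CC1=C(C)C[C@]2(O)C[C@H](C)C(=O)[C@H](C)[C@@H]2[C@@H]1/C=C(\C)CO[Si](C)(C)C(C)(C)C
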